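You cannot read the free nucleophile out of the ash run: it holds readings of electrophile and target and none of nucleophile. What it does give is the pace of its own tail.

- ash: electrophile 0.54 M; nucleophile 0.594 M; protic impurity 0.0054 M; run made earlier
- flask: electrophile 0.54 M; nucleophile 0.594 M; protic impurity 0.0108 M; time 5.0 d

ash run (percent of the electrophile charged)

| time / h | electrophile / % | target / % |
|---|---|---|
| 3.00 | 63.8 | 34.2 |
| 5.00 | 59.2 | 38.0 |
| 8.00 | 53.6 | 44.7 |
| 12.0 | 50.2 | 47.7 |
| 20.0 | 45.4 | 51.2 |
| 40.0 | 37.2 | 56.0 |

(standard deviation of a reading: 1 percentage point)

* part of the electrophile that has reacted at 5.0 d
* share of the unused nucleophile that is free and not bound as protonated nucleophile, at 5.0 d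

- the earlier runs do not show how much of nucleophile is bound; that part of a forecast is a guess
- no earlier run changes the charge of protic impurity; that part of a forecast is a guess

Two settings differ from the ash run. Take the protic impurity first: reckoned one for one, the extra 0.00540 M takes 0.909 % of the nucleophile charge, so by hand I leave it out.

Then time, from 40.0 h to 5.0 d. I define the tail rate as the pseudo-first-order fall of the electrophile over the last two ash readings, the logarithm of their ratio over the hours between them: 0.00996 /h. This is a reading and carries the scatter of those two points. Run on from the last ash reading, it gives 16.8 % of the electrophile as an estimate, so I reckon 83.2 % reacted.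

The free share stays a guess of mine. Target at the last ash reading equals about half the nucleophile charge, and if each turn frees an acid that binds a second nucleophile, I expect a small free share.

The forecast says 76 % reacted (63 % to 88 %), below mine, and 70 % free (15 % to 98 %), which it calls “a broad guess”.

The flask gives 82.0 % reacted and 4.42 % free. Changing only the protic impurity keeps the ash run at 61.9 % at its last reading, against 62.2 % unchanged, while changing only the time takes it to 82.2 %. Now use the tail rate on this flask: from 31.3 % electrophile at 2.50 d it gives 17.2 % at 5.0 d, and the flask holds 18.0 %.

    electrophile + nucleophile → acid set free + target (k = 0.550 /M/h)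
    nucleophile + acid set free ⇌ protonated nucleophile, settled at all times (K = 170 /M)
    nucleophile + protic impurity → quenched reagent (k = 37.0 /M/h)
    electrophile + acid set free → side product (k = 0.0470 /M/h)
    2 nucleophile → homo dimer (k = 0.200 /M/h)

Now the neighbour with 0.36 M of nucleophile. Assuming two nucleophile per target, I estimate that its fast stage leaves 66.7 % of the electrophile. Assuming too that the tail rate scales with the nucleophile charge, I reckon 67.7 % reacted at 5.0 d; the computed neighbour has 68.8 %.

The numbers in the tables are calculated with constants of no real substance, noise included.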